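**Plan**

1. Numbering (clerodane type): ring A = C1–C2(OH)–C3=C4–C5–C10; ring B = C5–C6–C7(OAc)–C8(Me)–C9(Me)–C10; ring C = C1–C10–C9–C11–C12(=O)–C13=C16 (seven-membered, C13–C16 are furan carbons); lactone = C4–C18(=O)–O–C19–C5.
2. Retrosynthesis: cut C12–C13 (furan acylation, ring C); trace the O–C18 lactone back to a bridged C19(=O)–O–C2 lactone; cut C1–C2 together with C5–C10 (rings A and B in one intramolecular 2-pyrone Diels–Alder reaction); cut C6–C7 (acyl cross-coupling of two fragments); cut C8–C9 (Ireland–Claisen).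
3. Enabling feature: in ring A, C19 on the quaternary C5 and the oxygen on C2 are cis and 1,4 across the C3=C4 bond that carries C18. Ring A is therefore a reductively opened 2-pyrone [4+2] adduct (pyrone ring = O, C19, C5, C4, C3, C2; C18 = ester on the pyrone).
4. Forward order: furyl carbinol → Claisen acid (C8, C9); pyrone fragment from ethyl vinyl ether; union at C6–C7; Diels–Alder closes rings A and B; C7 reduced and acetylated; bridged lactone opened, C19 reduced and closed onto C18; ring C last.
5. Stereochemistry: one carbinol centre is set by catalytic asymmetric alkynylation and relayed to C9 and C8 by the chair Claisen shift. C8 and C9 relay to C5, C10, C1 and C2 in the Diels–Alder step. C7 is set by equatorial hydride delivery.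

Key step: step 11

Remark: the ZnMe2/(R,R)-ProPhenol catalyst is taken to give the (R)-carbinol in step 1; if the sense of induction is the opposite, the (S,S)-ligand is used and nothing else changes.

**Route**

Step 1
Reactants: 1 tert-butyl(but-3-yn-1-yloxy)dimethylsilane; 2 furan-2-carbaldehyde
Product: 3 (R)-5-[(tert-butyldimethylsilyl)oxy]-1-(furan-2-yl)pent-2-yn-1-ol
Conditions: ZnMe2 (3 equiv), (R,R)-ProPhenol (10 mol %), Ph3P=O (20 mol %), toluene, 0 °C
Reagents that add atoms: none
Why: Catalytic asymmetric alkynylation of an aromatic aldehyde by a zinc alkynylide under a chiral dinuclear zinc catalyst; the ligand antipode fixes the (R)-carbinol, the only stereocentre set by a catalyst.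

Step 2
Reactants: 3 (R)-propargylic alcohol
Product: 4 (1R,2Z)-5-[(tert-butyldimethylsilyl)oxy]-1-(furan-2-yl)-3-iodopent-2-en-1-ol
Conditions: NaAlH2(OCH2CH2OMe)2, THF, 0 °C; then I2, −78 °C
Reagents that add atoms: iodine, II
Why: Hydroxyl-directed trans-hydroalumination of the propargylic alcohol puts aluminium on the distal alkyne carbon, and iodinolysis with retention should give the (Z)-3-iodoallylic alcohol.

Step 3
Reactants: 4 (Z)-vinyl iodide
Product: 5 (1R,2E)-5-[(tert-butyldimethylsilyl)oxy]-1-(furan-2-yl)-3-methylpent-2-en-1-ol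
Conditions: LiCuMe2 (5 equiv), Et2O, 0 °C
Reagents that add atoms: lithium dimethylcuprate, [Li+].C[Cu-]C
Why: Organocuprate cross-coupling of the vinyl iodide with retention of geometry fixes the trisubstituted alkene with the new methyl cis to the carbinol carbon.

Step 4
Reactants: 5 allylic alcohol
Product: 6 (1R,2E)-5-[(tert-butyldimethylsilyl)oxy]-1-(furan-2-yl)-3-methylpent-2-en-1-yl propanoate
Conditions: (EtCO)2O, Et3N, DMAP (cat.), CH2Cl2, 0 °C
Reagents that add atoms: propanoic anhydride, CCC(=O)OC(=O)CC
Why: DMAP-catalysed acylation of the secondary alcohol; no stereocentre is touched.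

Step 5
Reactants: 6 allylic propanoate
Product: 9 (2S,3R,4E)-3-{2-[(tert-butyldimethylsilyl)oxy]ethyl}-5-(furan-2-yl)-2,3-dimethylpent-4-enoic acid, via trimethylsilyl ketene acetal 7 (not isolated), via trimethylsilyl ester 8 (not isolated)
Conditions: LiN(iPr)2, THF/DMPU (4:1), −78 °C; Me3SiCl/Et3N; −78 → 40 °C; aq. citric acid
Reagents that add atoms: none
Why: Ireland–Claisen rearrangement: in THF/DMPU the enolate with the methyl cis to the O-metal is formed and silylated, and the chair [3,3] shift with the furyl group equatorial should transfer the carbinol chirality to the quaternary C9 and to C8 and leave the (E)-C10=C1 alkene.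

Step 6
Reactants: 10 ethoxyethene; 11 ethyl chlorooxoacetate
Product: 12 ethyl (3E)-4-ethoxy-2-oxobut-3-enoate
Conditions: neat, 0 °C → rt; then Et3N, Et2O, 0 °C
Reagents that add atoms: none
Why: Acylation of the enol ether at its nucleophilic β-carbon by the acid chloride followed by loss of HCl (β-acylation of vinyl ethers) gives the push–pull enone.

Step 7
Reactants: 12 keto ester; 13 ethyl 2-(triphenyl-λ5-phosphanylidene)propanoate
Product: 14 diethyl 2-[(E)-2-ethoxyethenyl]-3-methylbut-2-enedioate (either geometry at the new double bond)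
Conditions: toluene, 60 °C
Reagents that add atoms: none
Why: Wittig olefination of the activated α-keto ester carbonyl by the stabilised ylide; the geometry of the new alkene does not matter because it equilibrates in the next step.

Step 8
Reactants: 14 dienyl diester
Product: 15 ethyl 3-methyl-2-oxo-2H-pyran-4-carboxylate
Conditions: 2 M aq. HCl, AcOH, 70 °C
Reagents that add atoms: water, O
Why: Acid hydrolysis of the enol ether to the aldehyde and enol-lactonisation onto the ester that becomes cis by acid-mediated double-bond isomerisation should give the 2-pyrone (pyrone synthesis from 5-alkoxypenta-2,4-dienoates).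

Step 9
Reactants: 15 methylpyrone
Product: 16 ethyl 3-(bromomethyl)-2-oxo-2H-pyran-4-carboxylate
Conditions: NBS, AIBN (cat.), PhCF3, 85 °C
Reagents that add atoms: N-bromosuccinimide, BrN1C(=O)CCC1=O
Why: Wohl–Ziegler radical bromination of the methyl group, which is allylic to the pyrone double bond (a benzylic-type position).

Step 10
Reactants: 9 Claisen acid; 16 bromomethylpyrone
Product: 19 ethyl 3-[(3S,4R,5E)-4-{2-[(tert-butyldimethylsilyl)oxy]ethyl}-6-(furan-2-yl)-3,4-dimethyl-2-oxohex-5-en-1-yl]-2-oxo-2H-pyran-4-carboxylate, via acid chloride 17 (not isolated), via pyranylmethylzinc bromide 18 (not isolated)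
Conditions: 9, 1-chloro-N,N,2-trimethylprop-1-en-1-amine, CH2Cl2, 0 °C; 16, Zn, LiCl, THF, 0 °C; then Pd(PPh3)4 (5 mol %), THF, 0 °C → rt
Reagents that add atoms: none
Why: Negishi-type acylation: zinc insertion into the benzylic-type bromide and coupling with the acid chloride under zerovalent palladium catalysis should form the C6–C7 bond at the CH2 terminus, where the pyrone stays intact, and the neutral formation of the acid chloride protects C8 from epimerisation.

Step 11
Reactants: 19 pyrone–alkenylfuran ketone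
Product: 20 Diels–Alder adduct: trans-fused ring A/ring B system with C3=C4 (CO2Et on C4), a C19(=O)–O–C2 lactone bridge (2-oxabicyclo[2.2.2]oct-5-en-3-one), 7-ketone, 8-Me, 9-Me, 9-CH2CH2OTBS and furan-2-yl on C1; C1, C2, C5, C8, C9, C10 as in the target
Conditions: toluene (0.01 M), BHT (cat.), 110 °C, sealed tube
Reagents that add atoms: none
Why: Thermal intramolecular [4+2] cycloaddition in which the 2-pyrone of 19 (ring atoms O, C19, C5, C4, C3, C2) is the 4π component through C5=C4–C3=C2 and the (E)-C10=C1 alkene the 2π component; the closest known reaction type is the intramolecular Diels–Alder reaction of alkene-tethered 2-pyrones, which gives isolable 2-oxabicyclo[2.2.2]oct-5-en-3-ones when kept below the temperature of CO2 loss. Ring A closes as the six-membered ring of the concerted suprafacial cycloaddition (bonds C1–C2 and C5–C10) and ring B as the six-membered tether ring of a type 1 intramolecular Diels–Alder reaction through a chair-like C5–C6–C7–C8–C9–C10 array. C2 and C5 are tied by the lactone bridge, so that O on C2 and C19 on C5 are cis as in the target; C1 follows from the E geometry of the alkene (H-1 and H-10 trans); C10 relative to C5 follows from the endo position of the furyl group under the C3=C4 bond, which puts C9 exo on the side of the lactone bridge and gives the trans ring A/ring B junction. The face of the pyrone, and with it the absolute configuration of all four new centres, is relayed from C8 and C9: in the favoured tether chair the C8 methyl is equatorial and the methyl C20, the smaller group on C9, is axial over C19. The step needs the pyrone and not the alkenylfuran to act as the diene, which the pairing of the electron-poor ester-substituted pyrone with the electron-rich alkene and the unhindered pyrone terminus C2 should secure (the alternative mode would have to bond the fully substituted C4), and it needs the endo and facial selectivity argued above.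

Step 12
Reactants: 20 adduct ketone
Product: 21 7-hydroxy adduct (axial alcohol, C7 as in the target; otherwise as 20)
Conditions: NaBH4, THF/EtOH, −20 °C
Reagents that add atoms: none
Why: Borohydride reduction of the cyclohexanone; the axial face of C7 is blocked by the syn-axial C19 and C20, so hydride should enter equatorially and give the axial alcohol, and the ketone reacts far faster than the lactone or the ester.

Step 13
Reactants: 21 axial alcohol
Product: 22 7-acetoxy adduct (otherwise as 20)
Conditions: Ac2O, DMAP, pyridine, 40 °C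
Reagents that add atoms: acetic anhydride, CC(=O)OC(C)=O
Why: DMAP-catalysed acetylation of the hindered axial alcohol, the only free hydroxyl at this stage, which is why the acetate is placed before the C2 hydroxyl is set free.

Step 14
Reactants: 22 bridged lactone acetate
Product: 23 hydroxy acid: C19 carboxylic acid on C5, free 2-OH, C18 ethyl ester on C4, 7-OAc, 9-CH2CH2OTBS, 1-(furan-2-yl); all centres as in the target
Conditions: LiOH (1.2 equiv), THF/H2O, 0 °C; then 1 M HCl to pH 3
Reagents that add atoms: lithium hydroxide, [Li+].[OH-]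
Why: Saponification of the strained boat-shaped bridged lactone, which should open much faster than the hindered axial acetate or the conjugated ethyl ester, frees the C2 hydroxyl with retention (acyl–oxygen cleavage) and leaves C19 as the acid.

Step 15
Reactants: 23 hydroxy acid
Product: 25 hydroxy lactone diol: C4–C18(=O)–O–C19–C5 lactone, 2-OH, 7-OAc, 9-CH2CH2OH, 1-(furan-2-yl); all centres as in the target, via diol ester 24 (not isolated)
Conditions: BH3·THF, THF, 0 °C → rt; MeOH; then camphorsulfonic acid (cat.), MeOH, 40 °C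
Reagents that add atoms: none
Why: Borane reduces the carboxylic acid chemoselectively in the presence of both esters (acyloxyborane pathway), and acid in methanol should then close the five-membered lactone from the C19 hydroxyl onto the C18 ester and remove the primary silyl ether.

Step 16
Reactants: 25 hydroxy lactone diol
Product: 26 hydroxy lactone acid (C12 carboxylic acid; otherwise as 25)
Conditions: TEMPO (cat.), PhI(OAc)2, MeCN/H2O, rt
Reagents that add atoms: water, O
Why: Oxoammonium oxidation takes the unhindered primary alcohol to the acid through the aldehyde hydrate, primary alcohols reacting faster than the hindered secondary allylic C2 hydroxyl.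

Step 17
Reactants: 26 hydroxy lactone acid
Product: 29 target CNP0182929.1, via bis(trifluoroacetyl) mixed anhydride 27 (not isolated), via tetracyclic trifluoroacetate 28 (not isolated)
Conditions: (CF3CO)2O, CH2Cl2 (0.005 M), 0 °C → rt; then MeOH, aq. NaHCO3, 0 °C
Reagents that add atoms: none
Why: The mixed trifluoroacetic anhydride acylates furan C13 intramolecularly (Friedel–Crafts acylation; the free α-position C15 cannot be reached by the tether) and closes the seven-membered ring C, and the C2 trifluoroacetate formed in passing is methanolysed on work-up while the acetate stays.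

**Compound list**

1 | tert-butyl(but-3-yn-1-yloxy)dimethylsilane | C#CCCO[Si](C)(C)C(C)(C)C | starting material
2 | furan-2-carbaldehyde | O=Cc1ccco1 | starting material
3 | (R)-5-[(tert-butyldimethylsilyl)oxy]-1-(furan-2-yl)pent-2-yn-1-ol | O[C@@H](c1ccco1)C#CCCO[Si](C)(C)C(C)(C)C | intermediate
4 | (1R,2Z)-5-[(tert-butyldimethylsilyl)oxy]-1-(furan-2-yl)-3-iodopent-2-en-1-ol | O[C@@H](c1ccco1)/C=C(\I)CCO[Si](C)(C)C(C)(C)C | intermediate
5 | (1R,2E)-5-[(tert-butyldimethylsilyl)oxy]-1-(furan-2-yl)-3-methylpent-2-en-1-ol | O[C@@H](c1ccco1)/C=C(\C)CCO[Si](C)(C)C(C)(C)C | intermediate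
6 | (1R,2E)-5-[(tert-butyldimethylsilyl)oxy]-1-(furan-2-yl)-3-methylpent-2-en-1-yl propanoate | CCC(=O)O[C@@H](c1ccco1)/C=C(\C)CCO[Si](C)(C)C(C)(C)C | intermediate
7 | trimethylsilyl ketene acetal of 6 (C-methyl cis to OSiMe3) | C/C=C(\O[Si](C)(C)C)O[C@@H](c1ccco1)/C=C(\C)CCO[Si](C)(C)C(C)(C)C | intermediate
8 | trimethylsilyl (2S,3R,4E)-3-{2-[(tert-butyldimethylsilyl)oxy]ethyl}-5-(furan-2-yl)-2,3-dimethylpent-4-enoate | C[Si](C)(C)OC(=O)[C@@H](C)[C@](C)(CCO[Si](C)(C)C(C)(C)C)/C=C/c1ccco1 | intermediate
9 | (2S,3R,4E)-3-{2-[(tert-butyldimethylsilyl)oxy]ethyl}-5-(furan-2-yl)-2,3-dimethylpent-4-enoic acid | OC(=O)[C@@H](C)[C@](C)(CCO[Si](C)(C)C(C)(C)C)/C=C/c1ccco1 | intermediate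
10 | ethoxyethene | C=COCC | starting material
11 | ethyl chlorooxoacetate | CCOC(=O)C(=O)Cl | starting material
12 | ethyl (3E)-4-ethoxy-2-oxobut-3-enoate | CCO/C=C/C(=O)C(=O)OCC | intermediate
13 | ethyl 2-(triphenyl-λ5-phosphanylidene)propanoate | CCOC(=O)C(C)=P(c1ccccc1)(c1ccccc1)c1ccccc1 | starting material
14 | diethyl 2-[(E)-2-ethoxyethenyl]-3-methylbut-2-enedioate | CCO/C=C/C(C(=O)OCC)=C(C)C(=O)OCC | intermediate
15 | ethyl 3-methyl-2-oxo-2H-pyran-4-carboxylate | CCOC(=O)C1=C(C)C(=O)OC=C1 | intermediate
16 | ethyl 3-(bromomethyl)-2-oxo-2H-pyran-4-carboxylate | CCOC(=O)C1=C(CBr)C(=O)OC=C1 | intermediate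
17 | (2S,3R,4E)-3-{2-[(tert-butyldimethylsilyl)oxy]ethyl}-5-(furan-2-yl)-2,3-dimethylpent-4-enoyl chloride | ClC(=O)[C@@H](C)[C@](C)(CCO[Si](C)(C)C(C)(C)C)/C=C/c1ccco1 | intermediate
18 | {[4-(ethoxycarbonyl)-2-oxo-2H-pyran-3-yl]methyl}zinc bromide | CCOC(=O)C1=C(C[Zn]Br)C(=O)OC=C1 | intermediate
19 | ethyl 3-[(3S,4R,5E)-4-{2-[(tert-butyldimethylsilyl)oxy]ethyl}-6-(furan-2-yl)-3,4-dimethyl-2-oxohex-5-en-1-yl]-2-oxo-2H-pyran-4-carboxylate | CCOC(=O)C1=C(CC(=O)[C@@H](C)[C@](C)(CCO[Si](C)(C)C(C)(C)C)/C=C/c2ccco2)C(=O)OC=C1 | intermediate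
20 | Diels–Alder adduct (7-ketone, C19(=O)–O–C2 lactone bridge, C18 ethyl ester) | O=C1C[C@@]23C(=O)O[C@@H](C=C2C(=O)OCC)[C@@H](c2ccco2)[C@@H]3[C@@](C)(CCO[Si](C)(C)C(C)(C)C)[C@@H]1C | intermediate
21 | 7-hydroxy adduct (axial alcohol) | O[C@@H]1C[C@@]23C(=O)O[C@@H](C=C2C(=O)OCC)[C@@H](c2ccco2)[C@@H]3[C@@](C)(CCO[Si](C)(C)C(C)(C)C)[C@@H]1C | intermediate
22 | 7-acetoxy adduct | CC(=O)O[C@@H]1C[C@@]23C(=O)O[C@@H](C=C2C(=O)OCC)[C@@H](c2ccco2)[C@@H]3[C@@](C)(CCO[Si](C)(C)C(C)(C)C)[C@@H]1C | intermediate
23 | hydroxy acid (C19 acid, 2-OH, C18 ethyl ester) | CC(=O)O[C@@H]1C[C@@]2(C(=O)O)C(C(=O)OCC)=C[C@H](O)[C@@H](c3ccco3)[C@@H]2[C@@](C)(CCO[Si](C)(C)C(C)(C)C)[C@@H]1C | intermediate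
24 | diol ester (C19 CH2OH, 2-OH, C18 ethyl ester) | CC(=O)O[C@@H]1C[C@@]2(CO)C(C(=O)OCC)=C[C@H](O)[C@@H](c3ccco3)[C@@H]2[C@@](C)(CCO[Si](C)(C)C(C)(C)C)[C@@H]1C | intermediate
25 | hydroxy lactone diol (18,19-lactone, 2-OH, C12 CH2OH) | CC(=O)O[C@@H]1C[C@@]23COC(=O)C2=C[C@H](O)[C@@H](c2ccco2)[C@@H]3[C@@](C)(CCO)[C@@H]1C | intermediate
26 | hydroxy lactone acid (C12 carboxylic acid) | CC(=O)O[C@@H]1C[C@@]23COC(=O)C2=C[C@H](O)[C@@H](c2ccco2)[C@@H]3[C@@](C)(CC(=O)O)[C@@H]1C | intermediate
27 | bis(trifluoroacetyl) mixed anhydride (C2 trifluoroacetate, C12 acyl trifluoroacetate) | CC(=O)O[C@@H]1C[C@@]23COC(=O)C2=C[C@H](OC(=O)C(F)(F)F)[C@@H](c2ccco2)[C@@H]3[C@@](C)(CC(=O)OC(=O)C(F)(F)F)[C@@H]1C | intermediate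
28 | tetracyclic C2 trifluoroacetate (ring C closed) | CC(=O)O[C@@H]1C[C@@]23COC(=O)C2=C[C@H](OC(=O)C(F)(F)F)[C@H]2c4occc4C(=O)C[C@@](C)([C@@H]1C)[C@@H]23 | intermediate
29 | CNP0182929.1 | CC(=O)O[C@@H]1C[C@@]23COC(=O)C2=C[C@H](O)[C@H]2c4occc4C(=O)C[C@@](C)([C@@H]1C)[C@@H]23 | target

**Count and risks**

Total step count: 17. Longest linear sequence: 13 (steps 1–5 and 10–17).

Steps most likely to fail:

1. Step 11. What may go wrong: too little discrimination between the two faces of the pyrone by the C8/C9 relay, cycloaddition in a competing mode (alkenylfuran as diene, or tether endo), or loss of CO2 at the temperature needed. The fallback sets out from 19 and comes back at 20. Ketone 19 is reduced under reagent control (oxazaborolidine-catalysed borane reduction, catalyst antipode chosen for the 7S carbinol) to the (7S)-alcohol F1, which is silylated (Et3SiCl, imidazole) to the triethylsilyl ether F2. In the cycloaddition of F2 the silyloxy group is equatorial in the wanted tether chair and syn-axial to both C19 and the C9 arm in the unwanted one, so the facial relay is enforced by a third, temporary stereocentre. The adduct silyl ether F3 is desilylated at the secondary position (HF·pyridine, pyridine, THF, 0 °C) to the 7-epi alcohol F4, which is oxidised (Dess–Martin periodinane) to ketone 20.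

2. Step 10. What may go wrong: reaction of the zinc reagent through its vinylogous ring terminus, homocoupling of the bromide, or epimerisation at C8 through ketene formation from the hindered acid chloride. The fallback sets out from 16 and 9 (as acid chloride 17) and comes back at 19, with no organometal. Bromide 16 and PPh3 give the phosphonium bromide F5, which NaN(SiMe3)2 (THF, −78 °C) converts into the stabilised ylide F6. C-Acylation of the ylide with 17 (Et3N as acid acceptor) gives the acyl ylide F7, and reductive cleavage of the carbon–phosphorus bond (Zn, AcOH) gives ketone 19.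

3. Step 17. What may go wrong: trifluoroacetylation of the free furan α-position C15 in competition with the slow closure of a trans-fused seven-membered ring, or elimination of the C2 trifluoroacetate towards a C1=C2 diene. The fallback sets out from 26 and comes back at 29. Silylation (Et3SiCl, imidazole) gives the bis(triethylsilyl) derivative F8, whose silyl ester is hydrolysed on aqueous work-up to the C2 triethylsilyl ether acid F9. The acid chloride F10 (1-chloro-N,N,2-trimethylprop-1-en-1-amine) is cyclised with SnCl4 (CH2Cl2, −78 °C) to the tetracyclic silyl ether F11, and HF·pyridine gives 29.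

Further compounds
F1 | step 11 | ethyl 3-[(2S,3S,4R,5E)-4-{2-[(tert-butyldimethylsilyl)oxy]ethyl}-6-(furan-2-yl)-2-hydroxy-3,4-dimethylhex-5-en-1-yl]-2-oxo-2H-pyran-4-carboxylate | CCOC(=O)C1=C(C[C@H](O)[C@@H](C)[C@](C)(CCO[Si](C)(C)C(C)(C)C)/C=C/c2ccco2)C(=O)OC=C1
F2 | step 11 | triethylsilyl ether of F1 | CCOC(=O)C1=C(C[C@H](O[Si](CC)(CC)CC)[C@@H](C)[C@](C)(CCO[Si](C)(C)C(C)(C)C)/C=C/c2ccco2)C(=O)OC=C1
F3 | step 11 | Diels–Alder adduct with equatorial 7-triethylsilyloxy group (7-epi to 21) | CC[Si](CC)(CC)O[C@H]1C[C@@]23C(=O)O[C@@H](C=C2C(=O)OCC)[C@@H](c2ccco2)[C@@H]3[C@@](C)(CCO[Si](C)(C)C(C)(C)C)[C@@H]1C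
F4 | step 11 | 7-epi alcohol of the adduct (equatorial 7-OH) | O[C@H]1C[C@@]23C(=O)O[C@@H](C=C2C(=O)OCC)[C@@H](c2ccco2)[C@@H]3[C@@](C)(CCO[Si](C)(C)C(C)(C)C)[C@@H]1C
F5 | step 10 | {[4-(ethoxycarbonyl)-2-oxo-2H-pyran-3-yl]methyl}triphenylphosphonium bromide | CCOC(=O)C1=C(C[P+](c2ccccc2)(c2ccccc2)c2ccccc2)C(=O)OC=C1.[Br-]
F6 | step 10 | ethyl 2-oxo-3-[(triphenyl-λ5-phosphanylidene)methyl]-2H-pyran-4-carboxylate | CCOC(=O)C1=C(C=P(c2ccccc2)(c2ccccc2)c2ccccc2)C(=O)OC=C1
F7 | step 10 | acyl ylide (C6 carries the triphenylphosphoranylidene group; otherwise as 19) | CCOC(=O)C1=C(C(=P(c2ccccc2)(c2ccccc2)c2ccccc2)C(=O)[C@@H](C)[C@](C)(CCO[Si](C)(C)C(C)(C)C)/C=C/c2ccco2)C(=O)OC=C1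
F8 | step 17 | bis(triethylsilyl) derivative of 26 (C2 silyl ether, C12 silyl ester) | CC(=O)O[C@@H]1C[C@@]23COC(=O)C2=C[C@H](O[Si](CC)(CC)CC)[C@@H](c2ccco2)[C@@H]3[C@@](C)(CC(=O)O[Si](CC)(CC)CC)[C@@H]1C
F9 | step 17 | C2 triethylsilyl ether of acid 26 | CC(=O)O[C@@H]1C[C@@]23COC(=O)C2=C[C@H](O[Si](CC)(CC)CC)[C@@H](c2ccco2)[C@@H]3[C@@](C)(CC(=O)O)[C@@H]1C
F10 | step 17 | acid chloride of F9 | CC(=O)O[C@@H]1C[C@@]23COC(=O)C2=C[C@H](O[Si](CC)(CC)CC)[C@@H](c2ccco2)[C@@H]3[C@@](C)(CC(=O)Cl)[C@@H]1C
F11 | step 17 | C2 triethylsilyl ether of the target | CC(=O)O[C@@H]1C[C@@]23COC(=O)C2=C[C@H](O[Si](CC)(CC)CC)[C@H]2c4occc4C(=O)C[C@@](C)([C@@H]1C)[C@@H]23
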